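**Assumption (chemistry):** Digriseophene A is taken as the achiral, constitutionally symmetric bis-benzophenone of the given SMILES; it has no stereocentre, rotation about the crowded aryl–carbonyl bonds is assumed to be fast, and ketene acetal 10 is prepared fresh because it is moisture-sensitive.

## Analysis of the target

Digriseophene A, compound 19, is a symmetric dimer in which two identical benzophenone halves are joined by a single CH2 group linking C3 of one ring B to C3 of the other. Its only rings are four benzene rings and it has no stereocentre, so the problem is entirely one of constitution and regiochemistry. Ring B is a 2-acylphloroglucinol (ketone at C1 between hydroxyls at C2 and C6, methyl ether at C4, bridge at C3, hydrogen at C5), and ring A is an orsellinic-type ring (ketone at C1', methyl ether at C2', free hydroxyl at C4', methyl at C6', hydrogens at C3' and C5'). The sensitive features are six free phenols on electron-rich rings, a diaryl ketone that is benzylic to two rings and therefore reducible, and the diarylmethane bridge. The difficulty is threefold: the ketone is flanked on both sides by doubly ortho-substituted carbons, so acylation of either arene is slow and poorly regioselective; the oxygens must be told apart (C2' methylated but not C4', C4 methylated but not C2 and C6); and the bridging must touch ring B only and stop at the dimer. The plan rests on the substitution pattern of ring A: the run C6'(CH3)–C1'(acyl)–C2'(OMe)–C3'(H) is the C6–C5–C4–C3 diene of a 5-aroyl-4-methoxy-6-methyl-2-pyranone, and the remaining pair C4'(OH)–C5'(H) is the two-carbon unit of a ketene acetal. Ring A can therefore be grown onto a ketone that already carries ring B, and its two oxygens are distinguished by their origin, not by a selective alkylation.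

## Retrosynthetic reasoning

**Bridge.** Target 19 is cut at both aryl–CH2 bonds, giving two molecules of monomer 15 and formaldehyde 16. The cut is made here because it uses the symmetry and because C3 of ring B, ortho or para to three oxygens, is the most nucleophilic carbon of the monomer. The forward reaction has to select ring B over ring A and stop after one bridge.

**Phenol protection.** Monomer 15 is traced to its 2,6-di-O-benzyl ether 14. Benzyl ethers on ring B are chosen because they survive the acid released in the pyranone annulation and the hot, neutral cycloaddition, and because they come off by neutral hydrogenolysis that leaves both methyl ethers alone. The C4' hydroxyl needs no protection because it is only unmasked at the end of the key step.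

**Ring A (key disconnection).** In 14 the bonds C5'–C6' and C3'–C4' are cut, which leads to pyranone 7 and ketene acetal 10. Cutting here, and not at the aryl–carbonyl bond, means the hindered ketone is never made by acylating an arene. The C2' methoxy is already in place as the C4 methoxy of 7, and the C4' oxygen arrives as a silyl-masked hydroxyl. The forward step has to join the CH2 terminus of 10 to C6 of 7 and the acetal carbon to C3, then extrude the lactone bridge and one silyloxy group to reach the aromatic oxidation level without any oxidant.

**Ketene acetal.** Compound 10 is the O-silylated enolate of trimethylsilyl acetate 8; one O–Si bond is cut.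

**Methyl ether of the pyranone.** Pyranone 7 comes from hydroxypyranone 6 by cutting the C4–O–CH3 bond. The 4-hydroxy-2-pyranone is a vinylogous acid, so the forward reaction is a simple O-alkylation that must go to the C4 oxygen and not to the lactone carbonyl oxygen.

**Pyranone ring.** In 6 the bonds C4–C5 and O1–C2 are cut, giving aroylacetone 3 and malonyl dichloride 4. The central carbon of 3 becomes C5, the acetyl carbon with its methyl becomes C6, the acetyl oxygen becomes O1, and the aroyl group stays as the C5 substituent. The forward reaction needs C-acylation followed by lactonisation through the acetyl-side enol oxygen.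

**Diketone.** Compound 3 is cut between the former acetophenone methyl carbon and the new acetyl carbonyl, which leads back to methyl ketone 2; the forward reaction is a crossed Claisen acetylation.

**Ring B.** Compound 2 is the bis-benzyl ether of acetophenone 1, which already has the complete ring B oxygenation pattern with the C4 methyl ether in place. Ring B therefore needs no regiochemical decision at any stage.

## Alternatives that were turned down

Alternative 1: Ring A is carried as a cyclic vinylogous ester and aromatised late. The disconnection is at both C(=O)–C1' bonds of a molecule that already has the bridge. In the forward key step, two equivalents of the kinetic lithium enolate of 3-(benzyloxy)-5-methylcyclohex-2-en-1-one A2 are C-acylated by the bridged ring B bis(acid chloride) A3, giving the bis(6-aroyl-3-benzyloxy-5-methylcyclohexadienol) adduct A1.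
- For it: the route is two-directional, and the bridge is set before ring A exists. On this point it is stronger than the chosen route, whose last step must discriminate between rings A and B.
- Against it: A3 is a doubly ortho-substituted bis(acid chloride) that needs its own multi-step preparation, including a hard hydrolysis of a hindered ester. C- versus O-acylation of the enolate of A2, and proton transfer to the more acidic product, must be controlled twice on one molecule. A1 forms as a mixture of diastereomers, which is harmless but hard to analyse. After the key step, each half still needs dehydrogenation (with an oxidant that can also attack the electron-rich diarylmethane bridge and the benzyl ethers), methylation of a chelated C2' hydroxyl, and removal of six benzyl groups.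
- Comparison: the chosen strategy offers ring A at the aromatic oxidation level, with C2'-OMe and C4'-OH already differentiated, and no doubled late-stage operations. The price is one selectivity question in the final bridging.

Alternative 2: Ring B is built by a cycloaddition. With ring B numbered so that boron sits at C2, the disconnection cuts C2–C3 and C6–C1. In the forward key step, 3-methoxy-1,1-bis(trimethylsilyloxy)buta-1,3-diene A5 adds across the ring A alkynyl ketone boronate A6 and the adduct loses a silyloxy group, giving arylboronate A4 with boron at the second ortho position; the C–B bond is oxidised to the second hydroxyl later.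
- For it: a normal-demand cycloaddition between the very electron-rich diene A5 and the electron-poor alkyne A6 is electronically better matched than the push–pull pyranone of the chosen route, and should run under milder conditions. On the intrinsic ease of the ring-forming step it is the stronger proposal.
- Against it: it uses its one powerful step to build the ring whose pattern can simply be bought, and the harder ring A must then be assembled beforehand by classical, stepwise aromatic substitution with its own regiochemical problems. A6 is a fragile boryl ynone, prone to protodeboronation and conjugate addition. A further C–B oxidation of A4 is needed before hydrogenolysis and bridging, so the route is longer.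
- Comparison: the chosen strategy offers a shorter sequence in which ring B is never touched and ring A gets its substitution from the ring construction itself.

Alternative 3: A Michael–Claisen annulation gives a dihydro ring A. The disconnection cuts C1'–C6' and C3'–C4', as in the chosen route, but at the cyclohexanedione oxidation level. In the forward key step, under an alkoxide base the central carbon of aroylacetone 3 adds to methyl (E)-but-2-enoate A8 and the acetyl methyl then closes on the ester, giving 4-aroyl-5-methylcyclohexane-1,3-dione A7.
- For it: it shares 3 with the chosen route, uses only cheap anionic chemistry with no heat-sensitive silyl reagent, and on paper is one step shorter in total, with an equal longest linear sequence.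
- Against it: conjugate addition of a hindered, stabilised diketone anion to the β-substituted acrylate A8 is slow and reversible, and alkoxide can cleave the diketone. A7 has two enolic oxygens, of which only the one next to the aroyl-bearing carbon may be methylated, and nothing in the structure controls this. The ring must then be dehydrogenated in the presence of benzyl ethers.
- Comparison: the chosen strategy uses one extra carbon (lost as the lactone bridge) to settle both issues in advance, since the pyranone carries the methoxy at the right carbon and aromatises by extrusion, not oxidation.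

Key step: step 6

## Route

Step 1
Reactants: 1 (2',6'-dihydroxy-4'-methoxyacetophenone)
Product: 2 2',6'-bis(benzyloxy)-4'-methoxyacetophenone
Conditions: BnBr, K2CO3, DMF, 70 °C
Reagents that add atoms: benzyl bromide, BrCc1ccccc1
Why: Williamson ether synthesis; both phenols, including the chelated one, are O-benzylated in warm DMF, and the acetyl group deactivates the ring toward C-benzylation. Benzyl is chosen because it tolerates the HCl of step 3 and the heating of step 6 and is removed under neutral conditions.

Step 2
Reactants: 2 (2',6'-bis(benzyloxy)-4'-methoxyacetophenone)
Product: 3 1-[2,6-bis(benzyloxy)-4-methoxyphenyl]butane-1,3-dione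
Conditions: NaH, EtOAc, THF, reflux; then 1 M HCl
Reagents that add atoms: ethyl acetate, CCOC(C)=O
Why: Crossed Claisen condensation; the sodium enolate of the methyl ketone is acetylated by the ester and the equilibrium is pulled over by deprotonation of the 1,3-diketone. The carbonyl of 2 is screened by two ortho benzyloxy groups, so aldol addition of the ester enolate to it should not compete.

Step 3
Reactants: 3 (1-[2,6-bis(benzyloxy)-4-methoxyphenyl]butane-1,3-dione), 4 (malonyl dichloride)
Product: 6 5-[2,6-bis(benzyloxy)-4-methoxybenzoyl]-4-hydroxy-6-methyl-2H-pyran-2-one, via triketo acid chloride 5 (not isolated)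
Conditions: 4 (1.05 equiv), CH2Cl2, 0 °C → 40 °C, N2 sweep, no base
Reagents that add atoms: none
Why: Known annulation of 1,3-diketones with malonyl dichloride to 5-acyl-4-hydroxy-2-pyranones; C-acylation at the central carbon gives 5, an enol oxygen closes on the second acid chloride, and the ring settles as the 4-hydroxy-2-pyranone. Closure is expected through the acetyl-side oxygen (6-methyl, 5-aroyl), in line with the usual behaviour of aroylacetones and reinforced here by the two ortho benzyloxy groups that screen the aroyl oxygen. Benzyl aryl ethers should tolerate anhydrous HCl in CH2Cl2 at this temperature, and the near-stoichiometric amount of 4 limits a second acylation of the product at C3.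

Step 4
Reactants: 6 (5-[2,6-bis(benzyloxy)-4-methoxybenzoyl]-4-hydroxy-6-methyl-2H-pyran-2-one)
Product: 7 5-[2,6-bis(benzyloxy)-4-methoxybenzoyl]-4-methoxy-6-methyl-2H-pyran-2-one
Conditions: Me2SO4, K2CO3, acetone, reflux
Reagents that add atoms: dimethyl sulfate, COS(=O)(=O)OC
Why: O-Alkylation of a vinylogous acid; under K2CO3/acetone the anion of a 4-hydroxy-2-pyranone takes the hard methyl electrophile at the C4 oxygen, giving the 4-methoxy-2-pyranone and not the 2-methoxy-4-pyranone. This methoxy becomes the C2' ether of ring A.

Step 5
Reactants: 8 (trimethylsilyl acetate)
Product: 10 1,1-bis(trimethylsilyloxy)ethene, via lithium enolate 9 (not isolated)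
Conditions: LiN(i-Pr)2, THF, −78 °C; Me3SiCl, −78 °C → rt; distillation
Reagents that add atoms: chlorotrimethylsilane, C[Si](C)(C)Cl
Why: Standard preparation of a ketene bis(silyl) acetal; the silyl ester is enolised by lithium diisopropylamide and enolate 9 is silylated on oxygen by the hard silicon electrophile.

Step 6
Reactants: 7 (5-[2,6-bis(benzyloxy)-4-methoxybenzoyl]-4-methoxy-6-methyl-2H-pyran-2-one), 10 (1,1-bis(trimethylsilyloxy)ethene)
Product: 14 [2,6-bis(benzyloxy)-4-methoxyphenyl](4-hydroxy-2-methoxy-6-methylphenyl)methanone, via bridged lactone adduct 11 (not isolated), via cyclohexadiene bis-silyl ketal 12 (not isolated), via aryl trimethylsilyl ether 13 (not isolated)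
Conditions: 10 (5 equiv), toluene, 110 °C, sealed tube; then 1 M HCl, THF, rt
Reagents that add atoms: none
Why: Inverse-electron-demand Diels–Alder reaction of a 2-pyranone with a ketene acetal, followed by cycloreversion and elimination, the known way from 5-acyl- and 5-alkoxycarbonyl-2-pyranones to para-oxygenated aryl ketones and benzoates. The electron-rich CH2 terminus of 10 bonds to C6 of 7 and the acetal carbon to C3, either in one asynchronous event or through a zwitterion (oxocarbenium and dienolate) that collapses. Ring A is thus closed by a [4+2] cycloaddition of the C3=C4–C5=C6 diene with the C=C of 10, giving bridged lactone 11. Retro-[4+2] loss of CO2 from 11 gives cyclohexadiene 12, 1,2-elimination of trimethylsilanol across C4'–C5' aromatises it to silyl ether 13, and the acidic work-up frees phenol 14. No stereocentre is created in the product, because the two bridgehead centres of racemic 11 are destroyed on aromatisation. The step needs regioselectivity (oxygen at C4', not C5'); this is secured by the polarisation of the diene, because C6 is β to the aroyl ketone and δ to the lactone carbonyl and so is the electrophilic terminus, while C3 is the α-carbon of the lactone and takes the electrophilic acetal carbon. The C4 methoxy is carried unchanged into C2', so the two ring A oxygens are differentiated without any selective alkylation. Benzyl ethers, the aryl methyl ether and the ketone are inert to heating with a neutral ketene acetal.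

Step 7
Reactants: 14 ([2,6-bis(benzyloxy)-4-methoxyphenyl](4-hydroxy-2-methoxy-6-methylphenyl)methanone)
Product: 15 (2,6-dihydroxy-4-methoxyphenyl)(4-hydroxy-2-methoxy-6-methylphenyl)methanone
Conditions: H2 (1 atm), 10% Pd/C, EtOAc, rt
Reagents that add atoms: none
Why: Hydrogenolysis of benzyl aryl ethers; methyl ethers are inert. The ketone, screened by four ortho substituents and converted into a chelated vinylogous acid as soon as the first ring B phenol is freed, should resist reduction at 1 atm in a non-acidic solvent.

Step 8
Reactants: 15 ((2,6-dihydroxy-4-methoxyphenyl)(4-hydroxy-2-methoxy-6-methylphenyl)methanone, 2 equiv), 16 (formaldehyde)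
Product: 19 Digriseophene A, via hydroxymethyl monomer 17 (not isolated), via ortho-quinone methide 18 (not isolated)
Conditions: 37% aq. CH2O (0.45 equiv relative to 15), NaOH (1 equiv), MeOH–H2O, 0 °C → rt; then 1 M HCl
Reagents that add atoms: none
Why: Base-mediated hydroxymethylation (Lederer–Manasse type) of the acylphloroglucinol ring gives 17, which loses water to quinone methide 18; Michael addition of a second ring B phenoxide through C3 closes the bridge, as is known for methylene-bridged acylphloroglucinols. Ring B is expected to react in preference to ring A because C3 is ortho or para to three oxygens, whereas the free positions of ring A are activated by only two. The deficit of formaldehyde limits chain growth beyond the dimer, and unreacted 15 is recycled.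

## Compound list

1 | 2',6'-dihydroxy-4'-methoxyacetophenone | COc1cc(O)c(C(C)=O)c(O)c1 | starting material
2 | 2',6'-bis(benzyloxy)-4'-methoxyacetophenone | COc1cc(OCc2ccccc2)c(C(C)=O)c(OCc2ccccc2)c1 | intermediate
3 | 1-[2,6-bis(benzyloxy)-4-methoxyphenyl]butane-1,3-dione | COc1cc(OCc2ccccc2)c(C(=O)CC(C)=O)c(OCc2ccccc2)c1 | intermediate
4 | malonyl dichloride | O=C(Cl)CC(Cl)=O | starting material
5 | 4-acetyl-5-[2,6-bis(benzyloxy)-4-methoxyphenyl]-3,5-dioxopentanoyl chloride (formed in the flask) | COc1cc(OCc2ccccc2)c(C(=O)C(C(C)=O)C(=O)CC(Cl)=O)c(OCc2ccccc2)c1 | intermediate
6 | 5-[2,6-bis(benzyloxy)-4-methoxybenzoyl]-4-hydroxy-6-methyl-2H-pyran-2-one | COc1cc(OCc2ccccc2)c(C(=O)C2=C(C)OC(=O)C=C2O)c(OCc2ccccc2)c1 | intermediate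
7 | 5-[2,6-bis(benzyloxy)-4-methoxybenzoyl]-4-methoxy-6-methyl-2H-pyran-2-one | COC1=CC(=O)OC(C)=C1C(=O)c1c(OCc2ccccc2)cc(OC)cc1OCc1ccccc1 | intermediate
8 | trimethylsilyl acetate | CC(=O)O[Si](C)(C)C | starting material
9 | lithium 1-(trimethylsilyloxy)ethenolate (formed in the flask) | [Li+].[O-]C(=C)O[Si](C)(C)C | intermediate
10 | 1,1-bis(trimethylsilyloxy)ethene | C=C(O[Si](C)(C)C)O[Si](C)(C)C | intermediate
11 | 6-[2,6-bis(benzyloxy)-4-methoxybenzoyl]-5-methoxy-1-methyl-8,8-bis(trimethylsilyloxy)-2-oxabicyclo[2.2.2]oct-5-en-3-one (racemic, one enantiomer drawn; relative configuration fixed by the bridge; formed in the flask) | C[C@@]12CC(O[Si](C)(C)C)(O[Si](C)(C)C)[C@@H](C(=O)O1)C(OC)=C2C(=O)c1c(OCc2ccccc2)cc(OC)cc1OCc1ccccc1 | intermediate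
12 | [2,6-bis(benzyloxy)-4-methoxyphenyl][6-methoxy-2-methyl-4,4-bis(trimethylsilyloxy)cyclohexa-1,5-dien-1-yl]methanone (formed in the flask) | COc1cc(OCc2ccccc2)c(C(=O)C2=C(C)CC(O[Si](C)(C)C)(O[Si](C)(C)C)C=C2OC)c(OCc2ccccc2)c1 | intermediate
13 | [2,6-bis(benzyloxy)-4-methoxyphenyl][2-methoxy-6-methyl-4-(trimethylsilyloxy)phenyl]methanone (formed in the flask) | COc1cc(OCc2ccccc2)c(C(=O)c2c(C)cc(O[Si](C)(C)C)cc2OC)c(OCc2ccccc2)c1 | intermediate
14 | [2,6-bis(benzyloxy)-4-methoxyphenyl](4-hydroxy-2-methoxy-6-methylphenyl)methanone | COc1cc(OCc2ccccc2)c(C(=O)c2c(C)cc(O)cc2OC)c(OCc2ccccc2)c1 | intermediate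
15 | (2,6-dihydroxy-4-methoxyphenyl)(4-hydroxy-2-methoxy-6-methylphenyl)methanone | COc1cc(O)c(C(=O)c2c(C)cc(O)cc2OC)c(O)c1 | intermediate
16 | formaldehyde | C=O | starting material
17 | [2,6-dihydroxy-3-(hydroxymethyl)-4-methoxyphenyl](4-hydroxy-2-methoxy-6-methylphenyl)methanone (formed in the flask) | COc1cc(O)c(C(=O)c2c(C)cc(O)cc2OC)c(O)c1CO | intermediate
18 | 3-hydroxy-2-(4-hydroxy-2-methoxy-6-methylbenzoyl)-5-methoxy-6-methylidenecyclohexa-2,4-dien-1-one (formed in the flask) | COC1=CC(O)=C(C(=O)c2c(C)cc(O)cc2OC)C(=O)C1=C | intermediate
19 | Digriseophene A, bis[2,4-dihydroxy-3-(4-hydroxy-2-methoxy-6-methylbenzoyl)-6-methoxyphenyl]methane | COc1cc(O)c(C(=O)c2c(C)cc(O)cc2OC)c(O)c1Cc1c(OC)cc(O)c(C(=O)c2c(C)cc(O)cc2OC)c1O | target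

## Step count and least certain steps

Total step count: 8. Longest linear sequence: 7 (steps 1, 2, 3, 4, 6, 7, 8); step 5 is a one-step side branch.

**Step 6 (key step).** The cycloaddition may be too slow. Donation from the C4 methoxy group and twisting of the crowded aroyl carbonyl out of the pyranone plane both weaken the activation of C6, so thermal decay of 10 (oxygen-to-carbon silyl shift, adventitious hydrolysis) could outrun ring formation. A second failure path is conjugate addition at C6 followed by opening of the lactone without closure on C3. The fallback leaves the route at 3 and builds ring A by anionic acetoacetylation and aldol aromatisation. Diketone 3 with NaH and diketene in THF should be C-acylated at the central carbon, after which the new terminal methyl closes on the acetyl carbonyl and the ring dehydrates to [2,6-bis(benzyloxy)-4-methoxyphenyl](2,4-dihydroxy-6-methylphenyl)methanone F1. Its free, non-chelated C4' hydroxyl is benzylated selectively (BnBr, 1 equiv, K2CO3, acetone) to [4-(benzyloxy)-2-hydroxy-6-methylphenyl][2,6-bis(benzyloxy)-4-methoxyphenyl]methanone F2. The chelated C2' hydroxyl is then methylated (MeI, K2CO3, DMF, 60 °C) to [4-(benzyloxy)-2-methoxy-6-methylphenyl][2,6-bis(benzyloxy)-4-methoxyphenyl]methanone F3. Hydrogenolysis of all three benzyl ethers (H2, 10% Pd/C, EtOAc) rejoins the route at 15.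

**Step 3.** Lactonisation may proceed through the aroyl-side enol oxygen, which would put the aryl group at C6. The HCl released may also cause acylation of the electron-rich ring B or loss of a benzyl ether. The fallback leaves at 3 and separates the two bond formations. Soft enolisation (MgCl2, pyridine, CH2Cl2, 0 °C) and C-acylation with methyl 3-chloro-3-oxopropanoate should give methyl 4-acetyl-5-[2,6-bis(benzyloxy)-4-methoxyphenyl]-3,5-dioxopentanoate F4 without free HCl. F4 is then lactonised on its own with loss of methanol (DBU, toluene, 80 °C; then acidification), so the ring closure can be studied and steered separately; the sequence rejoins the route at 6.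

**Step 8.** Bridging may continue beyond the dimer, because each ring B of 19 keeps a nucleophilic C5–H. Ring A may also be attacked ortho to its C4' hydroxyl. The fallback leaves at 15 and makes the two C–C bonds one at a time. Aminomethylation with one equivalent of N,N-dimethylmethyleneiminium iodide in CH2Cl2 should give the Mannich base [3-[(dimethylamino)methyl]-2,6-dihydroxy-4-methoxyphenyl](4-hydroxy-2-methoxy-6-methylphenyl)methanone F5, whose site of substitution can be checked. Heating F5 with an excess of 15 in dioxane expels dimethylamine, and the quinone methide is captured by the monomer present in excess, which favours the dimer over higher oligomers; the sequence rejoins the route at 19.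

**Step 4.** Alkylation of the ambident pyranone anion may go to the lactone carbonyl oxygen or to C3. The fallback runs from 6 to 7 by a Mitsunobu etherification with methanol (PPh3, diisopropyl azodicarboxylate, THF, 0 °C → rt). This activates the alcohol partner and not a methyl electrophile and is known to favour the 4-alkoxy-2-pyranone; it makes no new compound.

**Step 7.** Over-reduction of the diaryl ketone to the carbinol or the methylene compound may occur, since its carbonyl carbon is benzylic to two rings. The fallback runs from 14 to 15 by Lewis-acid debenzylation (BCl3, pentamethylbenzene as benzyl-cation scavenger, CH2Cl2, −78 °C). It involves no reducing agent, and at this temperature the methyl ethers should remain; it makes no new compound.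

## Further compounds

F1 | step 6 | [2,6-bis(benzyloxy)-4-methoxyphenyl](2,4-dihydroxy-6-methylphenyl)methanone | COc1cc(OCc2ccccc2)c(C(=O)c2c(C)cc(O)cc2O)c(OCc2ccccc2)c1
F2 | step 6 | [4-(benzyloxy)-2-hydroxy-6-methylphenyl][2,6-bis(benzyloxy)-4-methoxyphenyl]methanone | COc1cc(OCc2ccccc2)c(C(=O)c2c(C)cc(OCc3ccccc3)cc2O)c(OCc2ccccc2)c1
F3 | step 6 | [4-(benzyloxy)-2-methoxy-6-methylphenyl][2,6-bis(benzyloxy)-4-methoxyphenyl]methanone | COc1cc(OCc2ccccc2)c(C(=O)c2c(C)cc(OCc3ccccc3)cc2OC)c(OCc2ccccc2)c1
F4 | step 3 | methyl 4-acetyl-5-[2,6-bis(benzyloxy)-4-methoxyphenyl]-3,5-dioxopentanoate | COC(=O)CC(=O)C(C(C)=O)C(=O)c1c(OCc2ccccc2)cc(OC)cc1OCc1ccccc1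
F5 | step 8 | [3-[(dimethylamino)methyl]-2,6-dihydroxy-4-methoxyphenyl](4-hydroxy-2-methoxy-6-methylphenyl)methanone | COc1cc(O)c(C(=O)c2c(C)cc(O)cc2OC)c(O)c1CN(C)C
F0 | step 4 | none | none
F0 | step 7 | none | none
A1 | alternative 1 | bis(6-aroyl-3-benzyloxy-5-methylcyclohexadienol) adduct of the bridged ring B dimer (enol form, one diastereomer drawn) | COc1cc(OCc2ccccc2)c(C(=O)C2=C(O)C=C(OCc3ccccc3)C[C@@H]2C)c(OCc2ccccc2)c1Cc1c(OC)cc(OCc2ccccc2)c(C(=O)C2=C(O)C=C(OCc3ccccc3)C[C@@H]2C)c1OCc1ccccc1
A2 | alternative 1 | 3-(benzyloxy)-5-methylcyclohex-2-en-1-one (racemic) | CC1CC(=O)C=C(OCc2ccccc2)C1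
A3 | alternative 1 | 3,3'-methylenebis[2,6-bis(benzyloxy)-4-methoxybenzoyl chloride] | COc1cc(OCc2ccccc2)c(C(Cl)=O)c(OCc2ccccc2)c1Cc1c(OC)cc(OCc2ccccc2)c(C(Cl)=O)c1OCc1ccccc1
A4 | alternative 2 | [2-hydroxy-4-methoxy-6-(4,4,5,5-tetramethyl-1,3,2-dioxaborolan-2-yl)phenyl](4-benzyloxy-2-methoxy-6-methylphenyl)methanone | COc1cc(O)c(C(=O)c2c(C)cc(OCc3ccccc3)cc2OC)c(B2OC(C)(C)C(C)(C)O2)c1
A5 | alternative 2 | 3-methoxy-1,1-bis(trimethylsilyloxy)buta-1,3-diene | C=C(OC)C=C(O[Si](C)(C)C)O[Si](C)(C)C
A6 | alternative 2 | 1-[4-(benzyloxy)-2-methoxy-6-methylphenyl]-3-(4,4,5,5-tetramethyl-1,3,2-dioxaborolan-2-yl)prop-2-yn-1-one | COc1cc(OCc2ccccc2)cc(C)c1C(=O)C#CB1OC(C)(C)C(C)(C)O1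
A7 | alternative 3 | 4-[2,6-bis(benzyloxy)-4-methoxybenzoyl]-5-methylcyclohexane-1,3-dione (enol form, racemic, one enantiomer drawn) | C[C@H]1CC(=O)CC(O)=C1C(=O)c1c(OCc2ccccc2)cc(OC)cc1OCc1ccccc1
A8 | alternative 3 | methyl (E)-but-2-enoate | C/C=C/C(=O)OC
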